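The cyclohexene is treated as a dearomatised anisole. C7 is set by catalysis on a flat 3-arylbutanoate. Birch reduction then unmasks a 6-alkyl-3-methylcyclohex-2-enone in which C2, the future ether carbon, is a ketone. Ring carbon C1, wedged between C2=O and exocyclic C7, is deliberately left stereolabile. One ketoreductase-catalysed dynamic reductive kinetic resolution funnels both C1 epimers of this keto acid into a single trans allylic alcohol, fixing C1 and C2 relative to C7 in one operation. The ether is then closed at the O–aryl bond (SNAr, retention at C2). C5–OH is relayed from the ring by allylic hydroxylation, and the curcuminoid chain is completed last.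

Key step: step 4

Numbering used in the text (bisabolane): C1 is the ring carbon bearing the side chain, C2 the ether carbon, C3=C4(CH3) the ring alkene, C5 the carbinol carbon, C6 the ring CH2, C7 the side-chain methine, C8 the side-chain CH2 and C9 the side-chain ketone.

Assumption: 1,3-diketones are written in the diketo form, except the target, which is written as the keto–enol tautomer given. The boron chelates are drawn as 1:1 dibutoxyboron diketonates.

Step 1
Reactants: 1 (2-methoxy-4-methylphenyl)boronic acid; 2 isopropyl (E)-but-2-enoate
Product: 3 isopropyl (3S)-3-(2-methoxy-4-methylphenyl)butanoate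
Conditions: [Rh(acac)(C2H4)2] (3 mol %), (R)-BINAP (3.3 mol %), 1 (2 equiv), dioxane/H2O 10:1, 100 °C
Reagents that add atoms: none
Why: Hayashi–Miyaura rhodium-catalysed asymmetric 1,4-addition, in which the aryl–Rh(I)/(R)-BINAP species carbometallates the (E)-enoate on the face left open by the ligand and sets C7 as (S) (the (S)-ligand is known to give (R)-3-arylbutanoates from (E)-crotonates), and hydrolysis of the oxa-π-allyl rhodium closes the cycle.

Step 2
Reactants: 3 isopropyl (3S)-3-(2-methoxy-4-methylphenyl)butanoate
Product: 4 (3S)-3-(2-methoxy-4-methylphenyl)butanoic acid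
Conditions: LiOH·H2O, THF/MeOH/H2O, 40 °C; then 1 M HCl
Reagents that add atoms: lithium hydroxide, [Li+].[OH-]
Why: Ester saponification (BAc2); C7 is β to the carboxyl group and carries no acidic hydrogen, so it is not touched.

Step 3
Reactants: 4 (3S)-3-(2-methoxy-4-methylphenyl)butanoic acid
Product: 6 (3S)-3-[(1RS)-4-methyl-2-oxocyclohex-3-en-1-yl]butanoic acid, via (3S)-3-(2-methoxy-4-methylcyclohexa-1,4-dien-1-yl)butanoic acid 5 (not isolated)
Conditions: Li, NH3(l)/THF/t-BuOH, −78 to −33 °C; NH4Cl; then 2 M HCl, THF, 40 °C
Reagents that add atoms: water, O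
Why: Birch reduction puts the two sp3 carbons at C3 and C6 so that OMe and both alkyl groups stay on double bonds (the thymol methyl ether to piperitone pattern), the carboxylate is inert to solvated electrons, and acid hydrolysis of the enol ether with migration of the β,γ-double bond into conjugation gives the enone; protonation at C1 is unselective, which is intended.

Step 4
Reactants: 6 (3S)-3-[(1RS)-4-methyl-2-oxocyclohex-3-en-1-yl]butanoic acid
Product: 7 (3S)-3-[(1R,2R)-2-hydroxy-4-methylcyclohex-3-en-1-yl]butanoic acid
Conditions: ketoreductase (NADPH-dependent short-chain dehydrogenase/carbonyl reductase, chosen by panel screening), NADP+ (cat.), i-PrOH (10% v/v), triethanolamine buffer pH 8.5–9.0, 35 °C, N2 sweep; extraction at pH 5, 0 °C, used at once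
Reagents that add atoms: none
Why: At pH 8.5–9 the C1–H of 6, the α′-hydrogen of the enone, exchanges through the cross-conjugated dienolate (the pendant carboxylate can reach it through a six-membered array as an internal general base), so the two C1 epimers interconvert, whereas C7, β to both carbonyl groups, has no pathway to epimerise. The ketoreductase binds only the (1R)-epimer productively and transfers the hydride of NADPH to the Si face of C2=O, and oxidation of isopropanol to acetone, which is swept out, regenerates NADPH and makes the reduction irreversible, so that the whole epimer pool should drain into 7. The closest known reaction type is the ketoreductase-catalysed dynamic reductive kinetic resolution of α-substituted cyclic ketones, δ-keto acids are accepted substrates of carbonyl reductases, and the p-menthane counterpart of this redox pair, isopiperitenone and (3S,4R)-trans-isopiperitenol with the same absolute sense, is interconverted by a short-chain dehydrogenase of mint. No ring is closed. C1 (R) is controlled by the epimer selection of the active site, which reads the ring together with the fixed C7 (S) branch, and C2 (R, hydroxyl trans to the side chain) by the facial delivery of hydride, which coincides with the intrinsically preferred axial attack on the half-chair with an equatorial side chain. The step needs 1,2- rather than 1,4-reduction, which is inherent to nicotinamide-dependent carbonyl reductases, discrimination of two epimers that differ only in the C1/C7 relation, which no small hydride reagent senses, and epimerisation faster than any reduction of the (1S)-epimer, which the acidity of the α′-position (piperitone-type enones racemise readily in mild base) and the internal carboxylate secure.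

Step 5
Reactants: 7 (3S)-3-[(1R,2R)-2-hydroxy-4-methylcyclohex-3-en-1-yl]butanoic acid; 8 4-fluoro-3-methoxybenzaldehyde
Product: 9 (3S)-3-[(1R,2R)-2-(4-formyl-2-methoxyphenoxy)-4-methylcyclohex-3-en-1-yl]butanoic acid
Conditions: KHMDS (2.1 equiv), THF/DMF, −20 °C; 8 (1.3 equiv), −20 to 23 °C; cold 1 M HCl to pH 4
Reagents that add atoms: none
Why: SNAr (addition–elimination through the Meisenheimer adduct para to the formyl group); the new bond is O–aryl and the C2–O bond is never broken, so the C2 configuration is retained, and the carboxylate is too weak a nucleophile to compete.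

Step 6
Reactants: 9 (3S)-3-[(1R,2R)-2-(4-formyl-2-methoxyphenoxy)-4-methylcyclohex-3-en-1-yl]butanoic acid; 10 tributyl(2-methylprop-1-en-1-yl)stannane
Product: 12 3-methoxy-4-({(1R,6R)-3-methyl-6-[(2S)-6-methyl-4-oxohept-5-en-2-yl]cyclohex-2-en-1-yl}oxy)benzaldehyde, via (3S)-3-[(1R,2R)-2-(4-formyl-2-methoxyphenoxy)-4-methylcyclohex-3-en-1-yl]butanoyl chloride 11 (not isolated)
Conditions: 1-chloro-N,N,2-trimethylprop-1-en-1-amine, CH2Cl2, 0 °C; then 10, Pd2(dba)3 (2.5 mol %), P(2-furyl)3 (10 mol %), THF, 23–40 °C
Reagents that add atoms: 1-chloro-N,N,2-trimethylprop-1-en-1-amine, CC(C)=C(Cl)N(C)C (chlorine of 11 only)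
Why: Neutral acid chloride formation followed by Migita–Kosugi–Stille acylation, which tolerates the aryl aldehyde; oxidative addition of the acyl chloride should outrun ionisation of the hindered allyl aryl ether, whose anti face is shielded by the C1 side chain, and no stereocentre is touched.

Step 7
Reactants: 12 3-methoxy-4-({(1R,6R)-3-methyl-6-[(2S)-6-methyl-4-oxohept-5-en-2-yl]cyclohex-2-en-1-yl}oxy)benzaldehyde
Product: 13 4-({(1R,4S,6R)-4-hydroxy-3-methyl-6-[(2S)-6-methyl-4-oxohept-5-en-2-yl]cyclohex-2-en-1-yl}oxy)-3-methoxybenzaldehyde
Conditions: SeO2 (0.3 equiv), t-BuOOH (2.5 equiv, decane), CH2Cl2, 0 to 23 °C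
Reagents that add atoms: selenium dioxide, O=[Se]=O; tert-butyl hydroperoxide, CC(C)(C)OO
Why: Riley-type selenium dioxide allylic hydroxylation (ene reaction, then [2,3]-sigmatropic shift): selenium attacks C3 of the only electron-rich alkene, takes the pseudoaxial C5–H of the ring CH2 at the more substituted terminus on the face anti to the equatorial C1 side chain, and returns oxygen to C5 on that same face, which sets C5 (S), cis to the aryloxy group, as in limonene to trans-carveol.

Step 8
Reactants: 14 (E)-4-(4-hydroxy-3-methoxyphenyl)but-3-en-2-one (dehydrozingerone); 15 1-acetyl-1H-benzotriazole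
Product: 16 (E)-6-(4-hydroxy-3-methoxyphenyl)hex-5-ene-2,4-dione (feruloylacetone)
Conditions: LiHMDS (3.2 equiv), THF, −78 °C; 15 (1.05 equiv), −78 to 0 °C; 1 M HCl
Reagents that add atoms: none
Why: Claisen-type C-acylation of a ketone enolate with an N-acylbenzotriazole; three equivalents of base cover the phenol, the methyl ketone and the more acidic diketone product, the enolate carbon is far more reactive than the lithium phenoxide, and no stereocentre is formed.

Step 9
Reactants: 13 4-({(1R,4S,6R)-4-hydroxy-3-methyl-6-[(2S)-6-methyl-4-oxohept-5-en-2-yl]cyclohex-2-en-1-yl}oxy)-3-methoxybenzaldehyde; 16 (E)-6-(4-hydroxy-3-methoxyphenyl)hex-5-ene-2,4-dione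
Product: 19 bisabolocurcumin ether, via dibutoxyboron chelate of feruloylacetone 17 (not isolated), via dibutoxyboron chelate of bisabolocurcumin ether 18 (not isolated)
Conditions: 16, B2O3 (0.7 equiv), EtOAc, 70 °C; 13, B(On-Bu)3 (2 equiv); n-BuNH2 (0.3 equiv, slow addition), 70 °C; then 10% aq citric acid, 40 °C
Reagents that add atoms: tributyl borate, CCCCOB(OCCCC)OCCCC, and boron oxide, O=BOB=O (boron and butoxy groups of 17 and 18 only)
Why: Pabon-type boron-templated aldol condensation: chelation of the 1,3-diketone blocks Knoevenagel reaction at the central carbon and acidifies the terminal methyl group, whose amine-promoted condensation with the aryl aldehyde gives the (E)-enone, the isolated β,β-dimethyl enone is far less C–H acidic, mild acid hydrolysis frees the keto–enol without ionising the allylic ether, and no sp3 stereocentre is touched.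

Compound list
1 | (2-methoxy-4-methylphenyl)boronic acid | COc1cc(C)ccc1B(O)O | starting material
2 | isopropyl (E)-but-2-enoate | C/C=C/C(=O)OC(C)C | starting material
3 | isopropyl (3S)-3-(2-methoxy-4-methylphenyl)butanoate | COc1cc(C)ccc1[C@@H](C)CC(=O)OC(C)C | intermediate
4 | (3S)-3-(2-methoxy-4-methylphenyl)butanoic acid | COc1cc(C)ccc1[C@@H](C)CC(=O)O | intermediate
5 | (3S)-3-(2-methoxy-4-methylcyclohexa-1,4-dien-1-yl)butanoic acid | COC1=C(CC=C(C)C1)[C@@H](C)CC(=O)O | intermediate
6 | (3S)-3-[(1RS)-4-methyl-2-oxocyclohex-3-en-1-yl]butanoic acid (both C1 epimers) | CC1=CC(=O)C(CC1)[C@@H](C)CC(=O)O | intermediate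
7 | (3S)-3-[(1R,2R)-2-hydroxy-4-methylcyclohex-3-en-1-yl]butanoic acid | O[C@H]1C=C(C)CC[C@@H]1[C@@H](C)CC(=O)O | intermediate
8 | 4-fluoro-3-methoxybenzaldehyde | COc1cc(C=O)ccc1F | starting material
9 | (3S)-3-[(1R,2R)-2-(4-formyl-2-methoxyphenoxy)-4-methylcyclohex-3-en-1-yl]butanoic acid | COc1cc(C=O)ccc1O[C@H]1C=C(C)CC[C@@H]1[C@@H](C)CC(=O)O | intermediate
10 | tributyl(2-methylprop-1-en-1-yl)stannane | CCCC[Sn](CCCC)(CCCC)C=C(C)C | starting material
11 | (3S)-3-[(1R,2R)-2-(4-formyl-2-methoxyphenoxy)-4-methylcyclohex-3-en-1-yl]butanoyl chloride | COc1cc(C=O)ccc1O[C@H]1C=C(C)CC[C@@H]1[C@@H](C)CC(=O)Cl | intermediate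
12 | 3-methoxy-4-({(1R,6R)-3-methyl-6-[(2S)-6-methyl-4-oxohept-5-en-2-yl]cyclohex-2-en-1-yl}oxy)benzaldehyde | COc1cc(C=O)ccc1O[C@H]1C=C(C)CC[C@@H]1[C@@H](C)CC(=O)C=C(C)C | intermediate
13 | 4-({(1R,4S,6R)-4-hydroxy-3-methyl-6-[(2S)-6-methyl-4-oxohept-5-en-2-yl]cyclohex-2-en-1-yl}oxy)-3-methoxybenzaldehyde | COc1cc(C=O)ccc1O[C@H]1C=C(C)[C@@H](O)C[C@@H]1[C@@H](C)CC(=O)C=C(C)C | intermediate
14 | (E)-4-(4-hydroxy-3-methoxyphenyl)but-3-en-2-one (dehydrozingerone) | CC(=O)/C=C/c1ccc(O)c(OC)c1 | starting material
15 | 1-acetyl-1H-benzotriazole | CC(=O)n1nnc2ccccc21 | starting material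
16 | (E)-6-(4-hydroxy-3-methoxyphenyl)hex-5-ene-2,4-dione (feruloylacetone) | CC(=O)CC(=O)/C=C/c1ccc(O)c(OC)c1 | intermediate
17 | dibutoxyboron chelate of feruloylacetone | CC1=CC(/C=C/c2ccc(O)c(OC)c2)=[O+][B-](OCCCC)(OCCCC)O1 | intermediate
18 | dibutoxyboron chelate of bisabolocurcumin ether | COc1cc(/C=C/C2=CC(/C=C/c3ccc(O[C@H]4C=C(C)[C@@H](O)C[C@@H]4[C@@H](C)CC(=O)C=C(C)C)c(OC)c3)=[O+][B-](OCCCC)(OCCCC)O2)ccc1O | intermediate
19 | bisabolocurcumin ether | COc1cc(/C=C/C(=O)/C=C(O)/C=C/c2ccc(O[C@H]3C=C(C)[C@@H](O)C[C@@H]3[C@@H](C)CC(=O)C=C(C)C)c(OC)c2)ccc1O | target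

Total steps: 9. Longest linear sequence: 8 (steps 1–7 and 9; step 8 is a one-step side branch).

Steps most likely to fail

Step 4. Epimerisation at C1 may be too slow relative to reduction. The enzyme may also discriminate the two epimers incompletely, which would erode the diastereomeric purity, and the δ-hydroxy acid may lactonise on acidic work-up. The fallback sets out from 6 and comes back at 7, replacing the dynamic enzymatic resolution by substrate-controlled reduction, separation and recycling. Luche reduction (NaBH4, CeCl3, MeOH, −40 °C) of the sodium salt of 6 should reduce each C1 epimer by axial attack to its trans alcohol. This gives 7 and (3S)-3-[(1S,2S)-2-hydroxy-4-methylcyclohex-3-en-1-yl]butanoic acid F1. The two diastereomers are separated by chromatography or by fractional crystallisation of their dicyclohexylammonium salts. F1 is returned to 6 by MnO2 oxidation, which re-opens the C1 epimerisation.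

Step 7. The risks are competing attack at the ring methyl group, over-oxidation of the new allylic alcohol to the enone, incomplete facial selectivity at C5, and oxidation of the aryl aldehyde by peroxidic selenium species. The fallback sets out from 12 and comes back at 13, and it replaces the ene/[2,3] manifold by hydrogen abstraction and oxygen rebound in an enzyme pocket. The enzyme would be a cytochrome P450 monooxygenase of the limonene-6-hydroxylase type or an engineered P450-BM3 variant (alternatively a fungal unspecific peroxygenase with H2O2). It is screened for hydroxylation of the ring CH2 next to the methyl-bearing alkene carbon on the face anti to the side chain. No new compound is made (F0).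

Step 5. Addition–elimination of the hindered secondary alkoxide at a fluoroarene that carries an ortho methoxy group may be slow. That would leave time for hydride transfer or Tishchenko-type consumption of the aldehyde. The fallback sets out from 7 and comes back at 9, and it changes the mechanism of O–aryl bond formation to ligand coupling at iodine(III), again with retention at C2. Commercial 4-iodo-3-methoxybenzaldehyde is oxidised (mCPBA, TsOH·H2O, MeCN) and trapped with 1,3,5-trimethoxybenzene to give (4-formyl-2-methoxyphenyl)(2,4,6-trimethoxyphenyl)iodonium tosylate F2. The dipotassium salt of 7 (t-BuOK, toluene/THF, 23 °C) is then arylated with F2. The electron-poor aryl group should be transferred and the trimethoxyphenyl group should stay on iodine.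

Further compounds
F1 | step 4 | (3S)-3-[(1S,2S)-2-hydroxy-4-methylcyclohex-3-en-1-yl]butanoic acid | O[C@@H]1C=C(C)CC[C@H]1[C@@H](C)CC(=O)O
F2 | step 5 | (4-formyl-2-methoxyphenyl)(2,4,6-trimethoxyphenyl)iodonium tosylate | COc1cc(C=O)ccc1[I+]c1c(OC)cc(OC)cc1OC.Cc1ccc(cc1)S(=O)(=O)[O-]
F0 | step 7 | none | none
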